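The route rests on cutting the aryl ester O–C(=O) bond of a 3-hydroxybenzofuran-2(3H)-one. In the target the quaternary carbinol carbon stands ortho to the phenol O–H on the benzene ring, so that oxygen can close a five-membered lactone onto one of two ester carbons that later become the two CH2O arms. A chiral phosphoric acid is to make that choice in one operation: it closes the ring, sets the quaternary centre, tells the arms apart (aryl lactone against tert-butyl ester) and masks the phenol. The precursor is a di-tert-butyl 2-aryl-2-hydroxymalonate with free phenol and tertiary OH, already carrying the (R)-2-methylbutanoate.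

Key step: step 5

Remark: because the precursor already holds the (R) centre of the side chain, its two ester groups are diastereotopic, not enantiotopic; the closure is a catalyst-controlled choice between two groups, and which catalyst enantiomer gives the (3S) lactone has to be assigned in a first run (both are equally available).

Remark: the structure of the precursor is kept unchanged (two bulky tert-butyl esters, no protecting group on phenol or tertiary OH); the added precautions are a non-nucleophilic magnesium base, a cold quench and exclusion of acid until the ring closure.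

Step 1
Reactants: 1 3-hydroxybenzyl alcohol; 2 (R)-2-methylbutanoic acid
Product: 3 (3-hydroxyphenyl)methyl (2R)-2-methylbutanoate
Conditions: PPh3, DIAD, THF, 0 °C to rt
Reagents that add atoms: none
Why: Mitsunobu esterification, in which the benzylic alcohol is activated as its alkoxyphosphonium ion and displaced by the carboxylate while the much less acidic phenol stays free; the acid is never activated at its carbonyl, so its (R) centre is kept, and no new stereocentre forms.

Step 2
Reactants: 4 di-tert-butyl malonate
Product: 5 di-tert-butyl 2-diazopropanedioate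
Conditions: 4-acetamidobenzenesulfonyl azide, Et3N, MeCN, 0 °C to rt
Reagents that add atoms: 4-acetamidobenzenesulfonyl azide, CC(=O)Nc1ccc(cc1)S(=O)(=O)N=[N+]=[N-]
Why: Regitz diazo transfer, in which the malonate enolate adds to the terminal nitrogen of the sulfonyl azide and the triazene collapses to the diazomalonate and the sulfonamide.

Step 3
Reactants: 5 di-tert-butyl 2-diazopropanedioate
Product: 6 di-tert-butyl 2-oxopropanedioate (di-tert-butyl ketomalonate)
Conditions: dimethyldioxirane (acetone solution), CH2Cl2, 0 °C to rt
Reagents that add atoms: dimethyldioxirane, CC1(C)OO1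
Why: Oxygen-atom transfer from the dioxirane to the diazo carbon with loss of N2, the known oxidation of 2-diazo-1,3-dicarbonyl compounds to vicinal tricarbonyl compounds; the neutral, anhydrous medium spares the tert-butyl esters and should give the keto form, not the hydrate.

Step 4
Reactants: 3 (3-hydroxyphenyl)methyl (2R)-2-methylbutanoate; 6 di-tert-butyl 2-oxopropanedioate
Product: 8 di-tert-butyl 2-hydroxy-2-[2-hydroxy-4-[[(2R)-2-methylbutanoyl]oxymethyl]phenyl]propanedioate, via chloromagnesium phenoxide 7 (not isolated)
Conditions: t-BuMgCl (1.0 equiv), PhMe, −20 °C; then 6, −20 to 20 °C; cold 0.5 M HCl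
Reagents that add atoms: tert-butylmagnesium chloride, CC(C)(C)[Mg]Cl (its MgCl is held only in intermediate 7 and leaves on work-up; 8 keeps no atom of it)
Why: Ortho-selective Friedel–Crafts hydroxyalkylation of a magnesium phenoxide, in which magnesium binds the very electrophilic keto group of 6 and delivers it through a six-membered chelate to the free ortho carbon para to the CH2O group (the other ortho carbon is flanked by two substituents); the hindered base only deprotonates the phenol, and no stereocentre forms because the two esters are identical.

Step 5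
Reactants: 8 di-tert-butyl 2-hydroxy-2-[2-hydroxy-4-[[(2R)-2-methylbutanoyl]oxymethyl]phenyl]propanedioate
Product: 9 tert-butyl (3S)-3-hydroxy-6-[[(2R)-2-methylbutanoyl]oxymethyl]-2-oxo-2,3-dihydro-1-benzofuran-3-carboxylate
Conditions: 3,3'-bis(2,4,6-triisopropylphenyl)-1,1'-binaphthyl-2,2'-diyl hydrogen phosphate (10 mol %, enantiomer chosen for the 3S configuration), PhMe, 35 °C
Reagents that add atoms: none
Why: Proposed new method: the phosphoric acid should act bifunctionally, its P=O oxygen accepting a hydrogen bond from the phenol O–H while its P–OH activates one ester carbonyl, so that the phenol oxygen adds to that carbonyl and the tetrahedral intermediate collapses with loss of tert-butanol (acid-catalysed transesterification by addition–elimination). The closest known reaction type is the chiral-phosphoric-acid-catalysed desymmetrising lactonisation of di-tert-butyl malonates carrying a tethered aliphatic hydroxyl group, which gives lactones with a quaternary α-carbon; a phenol nucleophile and an α-hydroxymalonate have not been shown, hence the label. The benzofuran-2(3H)-one ring closes in the 5-exo-trig mode. The new C3 stereocentre is controlled by the catalyst, whose 3,3'-aryl pocket decides which ester group is attacked, the remote side-chain centre being too far away to interfere. The step needs group selectivity between the two esters and chemoselectivity for ring closure over ester acidolysis; the bulk of the tert-butyl groups keeps uncatalysed closure slow, the tertiary OH cannot close a ring of its own, and the mild acidity of the catalyst should leave the second ester intact.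

Step 6
Reactants: 9 tert-butyl (3S)-3-hydroxy-6-[[(2R)-2-methylbutanoyl]oxymethyl]-2-oxo-2,3-dihydro-1-benzofuran-3-carboxylate
Product: 10 (3S)-3-hydroxy-6-[[(2R)-2-methylbutanoyl]oxymethyl]-2-oxo-2,3-dihydro-1-benzofuran-3-carboxylic acid
Conditions: CF3CO2H, CH2Cl2, 0 °C; evaporate cold, use at once
Reagents that add atoms: none
Why: Acidolysis of a tert-butyl ester with loss of the tert-butyl cation as isobutene; the aryl lactone, the benzylic ester (meta to the ring oxygen, so not ionisable) and the tertiary alcohol between two carbonyl groups should survive anhydrous acid, and the quaternary C3 cannot epimerise.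

Step 7
Reactants: 10 (3S)-3-hydroxy-6-[[(2R)-2-methylbutanoyl]oxymethyl]-2-oxo-2,3-dihydro-1-benzofuran-3-carboxylic acid
Product: 11 [(3S)-3-hydroxy-3-(hydroxymethyl)-2-oxo-2,3-dihydro-1-benzofuran-6-yl]methyl (2R)-2-methylbutanoate
Conditions: BH3·SMe2, THF, 0 °C; aq. NH4Cl
Reagents that add atoms: none
Why: Chemoselective borane reduction of a carboxylic acid through its acyloxyborane, which is much faster than borane reduction of lactones or esters (the standard way from lactone acids to hydroxymethyl lactones); C3 is not touched.

Step 8
Reactants: 11 [(3S)-3-hydroxy-3-(hydroxymethyl)-2-oxo-2,3-dihydro-1-benzofuran-6-yl]methyl (2R)-2-methylbutanoate; 12 angelic acid, (Z)-2-methylbut-2-enoic acid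
Product: 14 [(3S)-3-hydroxy-6-[[(2R)-2-methylbutanoyl]oxymethyl]-2-oxo-2,3-dihydro-1-benzofuran-3-yl]methyl (Z)-2-methylbut-2-enoate, via angelic 2,4,6-trichlorobenzoic anhydride 13 (not isolated)
Conditions: 12, 2,4,6-trichlorobenzoyl chloride, Et3N (1 equiv), PhMe, rt; then 11, 60 °C
Reagents that add atoms: 2,4,6-trichlorobenzoyl chloride, O=C(Cl)c1c(Cl)cc(Cl)cc1Cl (its aroyl group is held only in intermediate 13; 14 keeps no atom of it)
Why: Yamaguchi-type mixed-anhydride esterification run without a nucleophilic catalyst, the established way to angelates without Z-to-E isomerisation; the primary alcohol attacks the unhindered angeloyl carbonyl of 13, the tertiary OH is too hindered to react and the phenol is still masked in the lactone.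

Step 9
Reactants: 14 [(3S)-3-hydroxy-6-[[(2R)-2-methylbutanoyl]oxymethyl]-2-oxo-2,3-dihydro-1-benzofuran-3-yl]methyl (Z)-2-methylbut-2-enoate
Product: 15 [(2R)-2,3-dihydroxy-2-[2-hydroxy-4-[[(2R)-2-methylbutanoyl]oxymethyl]phenyl]propyl] (Z)-2-methylbut-2-enoate
Conditions: NaBH4 (in portions), THF/aq. NaH2PO4–Na2HPO4 buffer (pH 7.5), 0 °C, short contact; pH 5 quench
Reagents that add atoms: none
Why: Borohydride reduction of an activated aryl ester, in which hydride adds to the lactone carbonyl, the phenoxide leaves and the aldehyde is reduced on to CH2OH while the two alkyl esters are not attacked at 0 °C; the near-neutral pH and short time are meant to stop 1,2- and 1,3-acyl shifts that would exchange the two arms, and no bond at the quaternary centre is broken.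

Step 10
Reactants: 15 [(2R)-2,3-dihydroxy-2-[2-hydroxy-4-[[(2R)-2-methylbutanoyl]oxymethyl]phenyl]propyl] (Z)-2-methylbut-2-enoate
Product: 16 [(2R)-3-acetoxy-2-hydroxy-2-[2-hydroxy-4-[[(2R)-2-methylbutanoyl]oxymethyl]phenyl]propyl] (Z)-2-methylbut-2-enoate
Conditions: immobilised Candida antarctica lipase B, vinyl acetate, t-BuOMe, 30 °C
Reagents that add atoms: vinyl acetate, CC(=O)OC=C
Why: Lipase-catalysed transesterification with an enol ester, made irreversible by tautomerisation of vinyl alcohol to acetaldehyde; the enzyme should acetylate the primary aliphatic alcohol but neither the phenol nor the tertiary alcohol, and the neutral medium avoids acyl migration, so the configuration set in step 5 is carried into the target.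

Compound list
1 | 3-hydroxybenzyl alcohol | OCc1cccc(O)c1 | starting material
2 | (R)-2-methylbutanoic acid | CC[C@@H](C)C(=O)O | starting material
3 | (3-hydroxyphenyl)methyl (2R)-2-methylbutanoate | Oc1cccc(COC(=O)[C@H](C)CC)c1 | intermediate
4 | di-tert-butyl malonate | CC(C)(C)OC(=O)CC(=O)OC(C)(C)C | starting material
5 | di-tert-butyl 2-diazopropanedioate | CC(C)(C)OC(=O)C(=[N+]=[N-])C(=O)OC(C)(C)C | intermediate
6 | di-tert-butyl 2-oxopropanedioate | CC(C)(C)OC(=O)C(=O)C(=O)OC(C)(C)C | intermediate
7 | chloromagnesium 3-[[(2R)-2-methylbutanoyl]oxymethyl]phenoxide (formed in the flask) | Cl[Mg]Oc1cccc(COC(=O)[C@H](C)CC)c1 | intermediate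
8 | di-tert-butyl 2-hydroxy-2-[2-hydroxy-4-[[(2R)-2-methylbutanoyl]oxymethyl]phenyl]propanedioate | OC(C(=O)OC(C)(C)C)(C(=O)OC(C)(C)C)c1ccc(COC(=O)[C@H](C)CC)cc1O | intermediate
9 | tert-butyl (3S)-3-hydroxy-6-[[(2R)-2-methylbutanoyl]oxymethyl]-2-oxo-2,3-dihydro-1-benzofuran-3-carboxylate | O=C1Oc2cc(COC(=O)[C@H](C)CC)ccc2[C@]1(O)C(=O)OC(C)(C)C | intermediate
10 | (3S)-3-hydroxy-6-[[(2R)-2-methylbutanoyl]oxymethyl]-2-oxo-2,3-dihydro-1-benzofuran-3-carboxylic acid | O=C1Oc2cc(COC(=O)[C@H](C)CC)ccc2[C@]1(O)C(=O)O | intermediate
11 | [(3S)-3-hydroxy-3-(hydroxymethyl)-2-oxo-2,3-dihydro-1-benzofuran-6-yl]methyl (2R)-2-methylbutanoate | O=C1Oc2cc(COC(=O)[C@H](C)CC)ccc2[C@]1(O)CO | intermediate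
12 | angelic acid, (Z)-2-methylbut-2-enoic acid | C/C=C(/C)C(=O)O | starting material
13 | (Z)-2-methylbut-2-enoic 2,4,6-trichlorobenzoic anhydride (formed in the flask) | C/C=C(/C)C(=O)OC(=O)c1c(Cl)cc(Cl)cc1Cl | intermediate
14 | [(3S)-3-hydroxy-6-[[(2R)-2-methylbutanoyl]oxymethyl]-2-oxo-2,3-dihydro-1-benzofuran-3-yl]methyl (Z)-2-methylbut-2-enoate | C/C=C(/C)C(=O)OC[C@]1(O)C(=O)Oc2cc(COC(=O)[C@H](C)CC)ccc21 | intermediate
15 | [(2R)-2,3-dihydroxy-2-[2-hydroxy-4-[[(2R)-2-methylbutanoyl]oxymethyl]phenyl]propyl] (Z)-2-methylbut-2-enoate | C/C=C(/C)C(=O)OC[C@](O)(CO)c1ccc(COC(=O)[C@H](C)CC)cc1O | intermediate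
16 | [(2R)-3-acetoxy-2-hydroxy-2-[2-hydroxy-4-[[(2R)-2-methylbutanoyl]oxymethyl]phenyl]propyl] (Z)-2-methylbut-2-enoate | C/C=C(/C)C(=O)OC[C@](O)(COC(C)=O)c1ccc(COC(=O)[C@H](C)CC)cc1O | target

Total step count: 10. Longest linear sequence: 9 steps (from 4 through steps 2, 3, 4, 5, 6, 7, 8, 9 and 10).

Steps most likely to fail

First, step 5. The catalyst may discriminate poorly between the two ester groups, the catalysed closure may be slow enough for unselective background closure to compete, or a tert-butyl ester may be cleaved by acid before the ring closes. The fallback uses known chemistry and sets out from 8. The ring is closed without stereocontrol by ordinary acid-catalysed lactonisation of the phenol onto the neighbouring ester: diphenyl hydrogen phosphate if closure is easy, otherwise p-toluenesulfonic acid (10 mol %), in PhMe at 50 °C, stopped before the second tert-butyl ester is lost. This should give 9 together with its C3 epimer, tert-butyl (3R)-3-hydroxy-6-[[(2R)-2-methylbutanoyl]oxymethyl]-2-oxo-2,3-dihydro-1-benzofuran-3-carboxylate F1. The two differ only at C3 and are separated by preparative chromatography on a polysaccharide chiral stationary phase (amylose tris(3,5-dimethylphenylcarbamate)). The fallback comes back to the route at 9. F1 need not be discarded, since the sequence in the next paragraph turns it into 11.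

Second, step 6, together with the reduction that follows it. Acid 10 is a β-carbonyl acid whose decarboxylation would lead to an aromatic benzofuran enol, so carbon dioxide may be lost with destruction of the quaternary centre; borane may also attack the activated lactone next to the acid. The fallback exchanges the roles of the two arms and sets out from 8. Closure with the antipodal phosphoric acid (or the separation above) gives the C3 epimer tert-butyl (3R)-3-hydroxy-6-[[(2R)-2-methylbutanoyl]oxymethyl]-2-oxo-2,3-dihydro-1-benzofuran-3-carboxylate F1. NaBH4 in THF/EtOH at 0 °C reduces only its aryl lactone, the tert-butyl ester being too hindered, to tert-butyl (2S)-2,3-dihydroxy-2-[2-hydroxy-4-[[(2R)-2-methylbutanoyl]oxymethyl]phenyl]propanoate F2. CF3CO2H in CH2Cl2 then cleaves the tert-butyl ester to (2S)-2,3-dihydroxy-2-[2-hydroxy-4-[[(2R)-2-methylbutanoyl]oxymethyl]phenyl]propanoic acid F3. As a gem-disubstituted 2-hydroxyphenylacetic acid, F3 should relactonise onto the phenol under the acid, if needed on concentration from PhMe with a trace of p-toluenesulfonic acid. Because the former lactone carbon is now the CH2OH group and the former ester carbon the lactone, the product is 11 itself, where the fallback comes back to the route. No β-carbonyl acid and no borane appear.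

Third, step 9. Under the basic borohydride medium the angeloyl group may shift to the tertiary oxygen and on to the newly freed primary oxygen; this exchange of the two arms would erode configurational purity at the quaternary carbon. One of the alkyl esters may also be over-reduced. The fallback delivers the two hydrides separately, the second under acid, and sets out from 14. i-Bu2AlH (CH2Cl2, −78 °C) should stop at the cyclic hemiacetal [(3S)-2,3-dihydroxy-6-[[(2R)-2-methylbutanoyl]oxymethyl]-2,3-dihydro-1-benzofuran-3-yl]methyl (Z)-2-methylbut-2-enoate F4, a mixture of C2 anomers in which the phenol is still tied up. NaBH(OAc)3 in AcOH/MeCN at 0 °C then reduces the ring-opened hydroxy aldehyde by hydroxyl-directed hydride delivery, in a weakly acidic medium where acyl migration is slow. This gives 15, where the fallback comes back to the route.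

Further compounds
F1 | step 5 | tert-butyl (3R)-3-hydroxy-6-[[(2R)-2-methylbutanoyl]oxymethyl]-2-oxo-2,3-dihydro-1-benzofuran-3-carboxylate | O=C1Oc2cc(COC(=O)[C@H](C)CC)ccc2[C@@]1(O)C(=O)OC(C)(C)C
F2 | step 6 | tert-butyl (2S)-2,3-dihydroxy-2-[2-hydroxy-4-[[(2R)-2-methylbutanoyl]oxymethyl]phenyl]propanoate | CC(C)(C)OC(=O)[C@@](O)(CO)c1ccc(COC(=O)[C@H](C)CC)cc1O
F3 | step 6 | (2S)-2,3-dihydroxy-2-[2-hydroxy-4-[[(2R)-2-methylbutanoyl]oxymethyl]phenyl]propanoic acid | OC(=O)[C@@](O)(CO)c1ccc(COC(=O)[C@H](C)CC)cc1O
F4 | step 9 | [(3S)-2,3-dihydroxy-6-[[(2R)-2-methylbutanoyl]oxymethyl]-2,3-dihydro-1-benzofuran-3-yl]methyl (Z)-2-methylbut-2-enoate | C/C=C(/C)C(=O)OC[C@]1(O)C(O)Oc2cc(COC(=O)[C@H](C)CC)ccc21
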